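Compound numbers used below: **1**–**14** are the compounds of the route (**14** is the target), **A1**–**A6** belong to the rejected alternatives, **F1**–**F5** to the fallbacks.

## Analysis of the target

Target **14** is a macrocyclic diaryl ether in which ring A is a 1,3,5-trisubstituted benzene carrying one hydroxyl, the ether oxygen and one chain terminus. Ring B carries the ether oxygen at C1, hydroxyls at C2 and C4, and the other chain terminus at C6. The two rings are tied together by the ether oxygen and by an unbranched chain of fourteen methylene groups, so the macrocycle has 20 members: the oxygen, C1 and C6 of ring B, the fourteen chain carbons and three carbons of ring A. There is no stereocentre, and with so long a tether no configurationally stable planar chirality is expected, so the problem is one of connectivity only. The sensitive groups are the three phenols; ring B, oxygenated at C1, C2 and C4, is electron-rich and prone to oxidation, so the phenols are best kept as methyl ethers until the last step. Two things make the synthesis hard: the ether carbon C1 of ring B is flanked on both sides (oxygen at C2, chain at C6), and a 20-membered ring has to be closed against the entropic cost of bringing two remote chain ends together. The chain has no functional group to suggest a disconnection, but numbered from ring B its C7–C8 bond is the midpoint and lies across the ring from the ether oxygen. Cutting there leaves two seven-carbon arms of identical constitution, one on C6 of ring B and one on ring A, and the strategy rests on this.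

## Retrosynthetic reasoning

**14 ⇒ 13.** The three O–H groups are traced back to O–CH3 groups. Methyl ethers are already present in the cheap aromatic starting materials and survive ylides, hydrides, copper in pyridine and hydrogenation, so no protecting-group step is spent on the way in. The forward reaction is a single Lewis-acid cleavage that must leave the diaryl ether alone.

**13 ⇒ 12.** Unsaturation is reintroduced into the chain: C6–C9 become a conjugated 1,3-diyne. This turns the featureless central C7–C8 bond into an sp–sp bond, which can be made by coupling. The forward reaction is an exhaustive hydrogenation with no selectivity issue.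

**12 ⇒ 11.** The C7–C8 bond is cut, opening the 20-membered ring to bis-alkyne **11**, whose two arms are both hept-6-ynyl groups. This bond is chosen because it is the only chain bond whose cleavage gives identical halves, and because it is the bond farthest from the hindered C1 of ring B. Any other C–C cut would need two different arms built separately. Cutting the ether instead would place the hindered C–O bond formation in the macrocyclisation. Forward, a divalent copper oxidant has to join the two terminal alkyne carbons within one molecule and not between molecules.

**11 ⇒ 10 ⇒ 9.** Each terminal alkyne is taken back by one carbon to an aldehyde (Ohira–Bestmann alkynylation in the forward sense), giving dialdehyde **10**, and each aldehyde to a methyl ester, giving diester **9**. Both changes act on the two arms at once.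

**9 ⇒ 8 ⇒ 4 + 7.** Each arm is cut between its first and second carbon as a double bond. A double Wittig olefination of dialdehyde **4** with ylide **7** then installs both six-carbon ester arms in one operation, and hydrogenation removes the alkene geometry. Ylide **7** comes from phosphonium salt **6**, itself made from bromo ester **5**. The cut is placed at the benzylic position because both rings then need only a formyl group.

**4 ⇒ 2 + 3.** The diaryl ether is cut on the ring B side, giving aryl bromide **2** and phenol **3**. The formyl group that later becomes the arm sits ortho to the bromine in **2** and assists the copper-mediated C–O coupling. A cut on the ring A side would make a hindered, electron-poor salicylaldehyde-type phenol the nucleophile. The coupling is intermolecular and early, on small cheap pieces.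

**2 ⇒ 1.** The C–Br bond is traced to a C–H bond of aldehyde **1**; bromination should go to C2, para to one methoxy group and ortho to the other.

## Alternatives that were turned down

**Alternative 1:** The ring is opened at the O–C bond on the ring A side, with ring A not yet aromatic. Precursor **A1** is a ring B phenol whose fourteen-carbon chain ends in a 3-chlorocyclohex-2-enone. Forward, Cs2CO3 in dilute DMF would give the phenoxide, which adds to the β-carbon of the chloroenone and expels chloride, closing the 20-membered ring as racemic aryloxy-enone **A2**. Dehydrogenation would then turn the enone ring into ring A, and demethylation would follow.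

- For: the hindered ether is made without copper at a strongly electrophilic vinylogous acid chloride, and the stereocentre of **A2** disappears on aromatisation.
- Against: the di-ortho-substituted phenoxide has to perform the macrocyclisation, so the steric problem sits in the entropically hardest step. **A1** is unsymmetrical, with a fourteen-carbon chain bearing two different ends, and must be built linearly. Aromatising **A2** is an oxidation next to the very electron-rich ring B.
- Comparison: on ether formation itself this alternative is stronger, and it needs no hydrogenation after ring closure. The chosen route instead makes the ether intermolecularly on small pieces and grows both arms in one two-directional sequence, which should save several steps.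

**Alternative 2:** The chain is cut at C13–C14, next to ring A, but the bond is made by ring contraction. Precursor **A3** is a 21-membered sulfone with SO2 between the ring A benzylic carbon and C13. Forward, KOH on alumina with CBr2F2 would halogenate the sulfone α-carbon, close the episulfone and extrude SO2 (Ramberg–Bäcklund reaction), giving the 20-membered styrene-type alkene **A4**; hydrogenation and demethylation would follow.

- For: the large ring would be closed earlier by S-alkylation, among the most dependable macrocyclisations, and the C–C bond then forms within an existing ring.
- Against: one C–C bond costs three operations (sulfide closure, oxidation at sulfur, contraction). The two arms differ (thirteen carbons with sulfur on ring B, one carbon on ring A), so there is no two-directional economy. The same hindered diaryl ether coupling is still needed, and CBr2F2 is an ozone-depleting gas of restricted supply.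
- Comparison: on ring-closure reliability this alternative is probably stronger. The chosen route makes bond and ring in one step from a symmetrical precursor and is clearly shorter.

**Alternative 3:** The chain is cut at C1–C2, next to ring B. Precursor **A5** is a diaryl ether dialdehyde with a formyl group on C6 of ring B and a 13-oxotridecyl chain on ring A. Forward, TiCl3(dme)1.5 (trivalent titanium) reduced with Zn–Cu couple, with slow addition of **A5** in refluxing DME, would couple the two carbonyl carbons reductively (McMurry reaction) to give macrocyclic alkene **A6**; hydrogenation and demethylation would follow.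

- For: the formyl group that assists the ether coupling is used a second time as the coupling partner, the McMurry reaction has a strong record for large rings, and only one equivalent of hydrogen is needed afterwards.
- Against: the two carbonyls are unlike. The aryl aldehyde is reduced to its ketyl much more readily than the aliphatic one, so pinacol-type coupling between aryl aldehyde ends of different molecules competes with the mixed intramolecular coupling. Ring A must carry a long chain with a masked aldehyde through the etherification, so the building blocks are unsymmetrical and longer to make.
- Comparison: this is the closest competitor, at least equal on atom use and on precedent for the ring closure, with a similar step count. The chosen route offers two identical reacting termini, so there is no reactivity mismatch, mild non-reducing ring-closure conditions, and one cheap five-carbon reagent for both arms.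

Key step: step 8

## Route

Remark on the chemistry: compound **8** is drawn as the Z,Z isomer expected from a non-stabilised ylide; any E isomer is carried along, because step 5 saturates both double bonds.

Step 1
Reactants: 1 3,5-dimethoxybenzaldehyde
Product: 2 2-bromo-3,5-dimethoxybenzaldehyde
Conditions: Br2 (1.05 equiv), AcOH, rt
Reagents that add atoms: bromine, BrBr
Why: Electrophilic aromatic bromination. C2 is para to one methoxy group and ortho to the other and is less crowded than C4 between the two methoxy groups, so monobromination should go there; the formyl group and the limited amount of bromine hold back a second substitution.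

Step 2
Reactants: 2 2-bromo-3,5-dimethoxybenzaldehyde; 3 3-hydroxy-5-methoxybenzaldehyde
Product: 4 2-(3-formyl-5-methoxyphenoxy)-3,5-dimethoxybenzaldehyde
Conditions: CuI (10 mol%), picolinic acid (20 mol%), K3PO4 (2 equiv), DMSO, 90 °C
Reagents that add atoms: none
Why: Ullmann-type C–O coupling catalysed by monovalent copper. The coordinating formyl group ortho to bromine should assist oxidative addition and the picolinate ligand suits ortho-substituted partners; neither aldehyde is enolisable, so the phosphate base has no competing pathway.

Step 3
Reactants: 5 methyl 5-bromopentanoate
Product: 6 (5-methoxy-5-oxopentyl)triphenylphosphonium bromide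
Conditions: PPh3, MeCN, reflux
Reagents that add atoms: triphenylphosphine, c1ccc(cc1)P(c1ccccc1)c1ccccc1
Why: SN2 quaternisation of a primary alkyl bromide by the phosphine; the ester is a spectator.

Step 4
Reactants: 4 2-(3-formyl-5-methoxyphenoxy)-3,5-dimethoxybenzaldehyde; 6 (5-methoxy-5-oxopentyl)triphenylphosphonium bromide
Product: 8 methyl (5Z)-6-{2-[3-((1Z)-6-methoxy-6-oxohex-1-en-1-yl)-5-methoxyphenoxy]-3,5-dimethoxyphenyl}hex-5-enoate, via phosphorus ylide 7 (not isolated)
Conditions: 6 (2.6 equiv), NaN(SiMe3)2 (2.5 equiv), THF, −78 °C; then 4, −78 °C → rt
Reagents that add atoms: none
Why: Two-directional Wittig olefination with a non-stabilised ylide. The CH2 next to phosphorus is far more acidic than the CH2 next to the ester, so the hindered amide base should form 7 selectively at low temperature, and both aryl aldehydes are olefinated through oxaphosphetanes; the alkene geometry is of no consequence.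

Step 5
Reactants: 8 methyl (5Z)-6-{2-[3-((1Z)-6-methoxy-6-oxohex-1-en-1-yl)-5-methoxyphenoxy]-3,5-dimethoxyphenyl}hex-5-enoate
Product: 9 methyl 6-{2-[3-(6-methoxy-6-oxohexyl)-5-methoxyphenoxy]-3,5-dimethoxyphenyl}hexanoate
Conditions: H2 (1 atm), Pd/C, EtOAc, rt
Reagents that add atoms: none
Why: Heterogeneous catalytic hydrogenation of two disubstituted styrene-type double bonds; esters, methyl ethers and the diaryl ether are inert under these conditions.

Step 6
Reactants: 9 methyl 6-{2-[3-(6-methoxy-6-oxohexyl)-5-methoxyphenoxy]-3,5-dimethoxyphenyl}hexanoate
Product: 10 6-{2-[3-(6-oxohexyl)-5-methoxyphenoxy]-3,5-dimethoxyphenyl}hexanal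
Conditions: i-Bu2AlH (2.3 equiv), CH2Cl2, −78 °C; then MeOH, aq. potassium sodium tartrate
Reagents that add atoms: none
Why: Partial reduction of methyl esters with a dialkylaluminium hydride. The tetrahedral aluminium hemiacetal persists at −78 °C and releases the aldehyde only on work-up, which should stop the reduction at the aldehyde stage.

Step 7
Reactants: 10 6-{2-[3-(6-oxohexyl)-5-methoxyphenoxy]-3,5-dimethoxyphenyl}hexanal
Product: 11 1-(hept-6-yn-1-yl)-2-[3-(hept-6-yn-1-yl)-5-methoxyphenoxy]-3,5-dimethoxybenzene
Conditions: dimethyl (1-diazo-2-oxopropyl)phosphonate (3 equiv), K2CO3 (4 equiv), MeOH, 0 °C → rt
Reagents that add atoms: dimethyl (1-diazo-2-oxopropyl)phosphonate, COP(=O)(OC)C(=[N+]=[N-])C(C)=O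
Why: Ohira–Bestmann variant of the Seyferth–Gilbert homologation. Methoxide removes the acetyl group, the diazomethylphosphonate anion adds to each aldehyde in the manner of a Horner–Wadsworth–Emmons reaction, and loss of N2 with a 1,2-hydrogen shift gives the terminal alkyne; the carbonate base is too mild to cause aldol condensation.

Step 8
Reactants: 11 1-(hept-6-yn-1-yl)-2-[3-(hept-6-yn-1-yl)-5-methoxyphenoxy]-3,5-dimethoxybenzene
Product: 12 twenty-membered macrocyclic 1,3-diyne trimethyl ether (pentamethylene–buta-1,3-diynediyl–pentamethylene chain from ring B to ring A)
Conditions: Cu(OAc)2 (10 equiv), pyridine–MeCN (1:4), 60 °C; 11 added by syringe pump over 12 h, final concentration about 1 mM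
Reagents that add atoms: none
Why: This is the Eglinton variant of the Glaser coupling, and its closest precedent is the cyclisation of α,ω-diynes to macrocyclic 1,3-diynes. Pyridine and acetate remove the acidic proton from each copper-bound terminal alkyne of 11 to give a copper acetylide; two acetylides gather on a pair of divalent copper centres and the two alkynyl carbons, both nucleophilic, are joined while each copper drops to the monovalent state. The ring closes by end-to-end sp–sp union of the two arm termini, forming the C7–C8 bond and a 20-membered ring in which the stiff four-carbon diyne rod lies opposite the diaryl ether hinge and the two pentamethylene segments take up the remaining strain. No stereocentre is formed. The selectivity needed is ring closure over chain growth; it is secured by keeping the stationary concentration of uncyclised 11 very low (slow addition into excess oxidant) and is helped by the bent C–O–C angle of the ether, which turns the ortho arm of ring B and the meta arm of ring A towards the same side. Because both termini are the same alkyne, homocoupling is the wanted reaction and no cross-selectivity question arises. The methyl ethers and the diaryl ether are inert to the oxidant.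

Step 9
Reactants: 12 twenty-membered macrocyclic 1,3-diyne trimethyl ether (pentamethylene–buta-1,3-diynediyl–pentamethylene chain from ring B to ring A)
Product: 13 twenty-membered macrocyclic trimethyl ether (saturated tetradecamethylene chain from ring B to ring A)
Conditions: H2 (1 atm), Pd/C, EtOAc, rt
Reagents that add atoms: none
Why: Exhaustive catalytic hydrogenation; four equivalents of hydrogen turn the conjugated diyne into the central tetramethylene unit, and nothing else in 12 is reducible under these conditions.

Step 10
Reactants: 13 twenty-membered macrocyclic trimethyl ether (saturated tetradecamethylene chain from ring B to ring A)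
Product: 14 CNP0173380.0 (macrocyclic diaryl ether triphenol)
Conditions: BBr3 (6 equiv), CH2Cl2, −78 °C → rt, under Ar; then H2O
Reagents that add atoms: none
Why: Lewis-acid cleavage of aryl methyl ethers: boron binds the ether oxygen and bromide removes the methyl group by SN2. The diaryl ether oxygen carries no sp3 carbon and cannot be cleaved this way; argon and a degassed work-up protect the electron-rich ring B of the free triphenol.

## Compound list

1 | 3,5-dimethoxybenzaldehyde | COc1cc(C=O)cc(OC)c1 | starting material
2 | 2-bromo-3,5-dimethoxybenzaldehyde | COc1cc(OC)c(Br)c(C=O)c1 | intermediate
3 | 3-hydroxy-5-methoxybenzaldehyde | COc1cc(O)cc(C=O)c1 | starting material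
4 | 2-(3-formyl-5-methoxyphenoxy)-3,5-dimethoxybenzaldehyde | COc1cc(OC)c(Oc2cc(OC)cc(C=O)c2)c(C=O)c1 | intermediate
5 | methyl 5-bromopentanoate | COC(=O)CCCCBr | starting material
6 | (5-methoxy-5-oxopentyl)triphenylphosphonium bromide | COC(=O)CCCC[P+](c1ccccc1)(c1ccccc1)c1ccccc1.[Br-] | intermediate
7 | methyl 5-(triphenylphosphoranylidene)pentanoate (phosphorus ylide, not isolated) | COC(=O)CCCC=P(c1ccccc1)(c1ccccc1)c1ccccc1 | intermediate
8 | methyl (5Z)-6-{2-[3-((1Z)-6-methoxy-6-oxohex-1-en-1-yl)-5-methoxyphenoxy]-3,5-dimethoxyphenyl}hex-5-enoate | COC(=O)CCC/C=C\c1cc(OC)cc(OC)c1Oc1cc(OC)cc(/C=C\CCCC(=O)OC)c1 | intermediate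
9 | methyl 6-{2-[3-(6-methoxy-6-oxohexyl)-5-methoxyphenoxy]-3,5-dimethoxyphenyl}hexanoate | COC(=O)CCCCCc1cc(OC)cc(OC)c1Oc1cc(OC)cc(CCCCCC(=O)OC)c1 | intermediate
10 | 6-{2-[3-(6-oxohexyl)-5-methoxyphenoxy]-3,5-dimethoxyphenyl}hexanal | O=CCCCCCc1cc(OC)cc(OC)c1Oc1cc(OC)cc(CCCCCC=O)c1 | intermediate
11 | 1-(hept-6-yn-1-yl)-2-[3-(hept-6-yn-1-yl)-5-methoxyphenoxy]-3,5-dimethoxybenzene | C#CCCCCCc1cc(OC)cc(OC)c1Oc1cc(OC)cc(CCCCCC#C)c1 | intermediate
12 | twenty-membered macrocyclic 1,3-diyne trimethyl ether (pentamethylene–buta-1,3-diynediyl–pentamethylene chain from C6 of ring B to ring A; methoxy groups on C2 and C4 of ring B and on ring A) | COc1cc2cc(c1)Oc1c(OC)cc(OC)cc1CCCCCC#CC#CCCCCC2 | intermediate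
13 | twenty-membered macrocyclic trimethyl ether (saturated tetradecamethylene chain from C6 of ring B to ring A; tri-O-methyl derivative of the target) | COc1cc2cc(c1)Oc1c(OC)cc(OC)cc1CCCCCCCCCCCCCC2 | intermediate
14 | CNP0173380.0 (macrocyclic diaryl ether triphenol; ring A: one OH; ring B: ether oxygen at C1, OH at C2 and C4, chain at C6) | Oc1cc2cc(c1)Oc1c(O)cc(O)cc1CCCCCCCCCCCCCC2 | target

## Step count and least certain steps

Total step count: 10. Longest linear sequence: 9 steps (steps 1, 2 and 4 to 10, from **1** to **14**); the branch from **5** (step 3) joins at step 4.

**Step 8 (key step).** The most likely failure is chain growth overtaking ring closure. Closing a 20-membered ring costs entropy, so any build-up of uncyclised copper acetylide leads to open-chain and cyclic oligomers. The fallback makes the same C7–C8 bond reductively from two electrophilic carbons. It sets out from **11**: hydroboration of both terminal alkynes with dicyclohexylborane in THF and oxidation with NaBO3·4H2O (anti-Markovnikov hydration) should give 7-{2-[3-(7-oxoheptyl)-5-methoxyphenoxy]-3,5-dimethoxyphenyl}heptanal F1. McMurry coupling of the two identical aliphatic aldehydes (TiCl3(dme)1.5, trivalent titanium, reduced with Zn–Cu couple, DME, reflux, slow addition) should give the macrocyclic C7=C8 alkene trimethyl ether F2 as a mixture of geometric isomers. Hydrogenation over Pd/C returns to **13**.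

**Step 2.** The most likely failure is sluggish oxidative addition at a bromide flanked by formyl and methoxy groups, so that reduction of the C–Br bond or stalled conversion takes over. The fallback replaces copper catalysis by addition–elimination. It sets out from **1** and **3**: electrophilic fluorination of **1** with Selectfluor in MeCN should give 2-fluoro-3,5-dimethoxybenzaldehyde F3, and substitution of its fluoride by the phenoxide of **3** (K2CO3, DMSO, about 120 °C), activated by the ortho formyl group, returns to **4**. The para methoxy group weakens that activation, which is why this is the reserve and not the first choice.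

**Step 4.** The most likely failure is incomplete olefination of the more crowded ring B formyl group while the ylide is consumed by acylation on its own ester as the mixture warms. The fallback sets out from **4** and uses the ylide from (4-carboxybutyl)triphenylphosphonium bromide and excess KOt-Bu in THF, whose carboxylate cannot be acylated. It should give (5Z)-6-{2-[3-((1Z)-5-carboxypent-1-en-1-yl)-5-methoxyphenoxy]-3,5-dimethoxyphenyl}hex-5-enoic acid F4. Fischer esterification (MeOH, catalytic H2SO4) returns to **8**.

**Step 6.** The most likely failure is over-reduction: if the aluminium hemiacetal collapses before the quench, the freed aldehyde is reduced further, and with two ester groups mixtures of oxidation levels result. The fallback sets out from **9**: full reduction with LiAlH4 in THF should give 6-{2-[3-(6-hydroxyhexyl)-5-methoxyphenoxy]-3,5-dimethoxyphenyl}hexan-1-ol F5, and a double Swern oxidation (oxalyl chloride, DMSO, Et3N, −78 °C) returns to **10**.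

## Further compounds

F1 | step 8 | 7-{2-[3-(7-oxoheptyl)-5-methoxyphenoxy]-3,5-dimethoxyphenyl}heptanal | O=CCCCCCCc1cc(OC)cc(OC)c1Oc1cc(OC)cc(CCCCCCC=O)c1
F2 | step 8 | twenty-membered macrocyclic C7=C8 alkene trimethyl ether (E drawn; geometry removed by hydrogenation) | COc1cc2cc(c1)Oc1c(OC)cc(OC)cc1CCCCCC/C=C/CCCCCC2
F3 | step 2 | 2-fluoro-3,5-dimethoxybenzaldehyde | COc1cc(OC)c(F)c(C=O)c1
F4 | step 4 | (5Z)-6-{2-[3-((1Z)-5-carboxypent-1-en-1-yl)-5-methoxyphenoxy]-3,5-dimethoxyphenyl}hex-5-enoic acid | OC(=O)CCC/C=C\c1cc(OC)cc(OC)c1Oc1cc(OC)cc(/C=C\CCCC(=O)O)c1
F5 | step 6 | 6-{2-[3-(6-hydroxyhexyl)-5-methoxyphenoxy]-3,5-dimethoxyphenyl}hexan-1-ol | OCCCCCCc1cc(OC)cc(OC)c1Oc1cc(OC)cc(CCCCCCO)c1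
A1 | alternative 1 | rac-3-chloro-5-[14-(2-hydroxy-3,5-dimethoxyphenyl)tetradecyl]cyclohex-2-en-1-one | O=C1C=C(Cl)CC(C1)CCCCCCCCCCCCCCc1cc(OC)cc(OC)c1O
A2 | alternative 1 | racemic twenty-membered macrocyclic 3-aryloxycyclohex-2-enone (ring B oxygen on C3 of the enone, chain on C5) | O=C1C=C2CC(C1)CCCCCCCCCCCCCCc1cc(OC)cc(OC)c1O2
A3 | alternative 2 | 21-membered macrocyclic benzylic sulfone, trimethyl ether (SO2 between the ring A benzylic carbon and chain C13) | COc1cc2cc(c1)CS(=O)(=O)CCCCCCCCCCCCCc1cc(OC)cc(OC)c1O2
A4 | alternative 2 | twenty-membered macrocyclic C13=C14 alkene, trimethyl ether (E drawn) | COc1cc2cc(c1)/C=C/CCCCCCCCCCCCc1cc(OC)cc(OC)c1O2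
A5 | alternative 3 | 2-[3-methoxy-5-(13-oxotridecyl)phenoxy]-3,5-dimethoxybenzaldehyde | COc1cc(CCCCCCCCCCCCC=O)cc(Oc2c(OC)cc(OC)cc2C=O)c1
A6 | alternative 3 | twenty-membered macrocyclic C1=C2 alkene, trimethyl ether (E drawn) | COc1cc2cc(c1)Oc1c(OC)cc(OC)cc1/C=C/CCCCCCCCCCCC2
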